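**Strategy.** The butenolide ring (O1, C2, C3, C4, C5) is cut at O1–C5 and C3=C4. This reveals pyruvic acid (O1, C2, C3 and the C3 methyl) and a 2-enal in which C5 is the β-carbon, C4 the α-carbon and the formyl carbon the later C4 carboxyl. The key step joins both in one amine-catalysed domino. Reversible oxa-Michael addition of the carboxylic acid to the chiral iminium ion sets C5. Aldol condensation of the enamine onto the pyruvoyl ketone then closes the ring and locks the stereocentre. The precursor is achiral, unprotected (E)-18-oxooctadec-16-enoic acid; oxidation of the formyl group finishes the target.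

Key step: step 3

Remark: ring atoms are numbered as in furan-2(5H)-one (O1, C2 lactone carbonyl, C3 methyl-bearing, C4 carboxyl-bearing, C5 stereocentre); the (S)-amine is chosen on the usual face-shielding model of diarylprolinol silyl ethers, and its enantiomer would be taken if the sense proved opposite.

**Step 1**
Reactants: 1 16-hydroxyhexadecanoic acid
Product: 2 16-oxohexadecanoic acid
Conditions: TEMPO (10 mol%), PhI(OAc)2 (1.1 equiv), CH2Cl2/THF, rt
Reagents that add atoms: none
Why: Oxoammonium-catalysed (TEMPO) alcohol oxidation with PhI(OAc)2 as terminal oxidant should stop at the aldehyde in the absence of water and tolerates the free carboxylic acid; no stereocentre is formed.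

**Step 2**
Reactants: 2 16-oxohexadecanoic acid; 3 (triphenylphosphoranylidene)acetaldehyde
Product: 4 (E)-18-oxooctadec-16-enoic acid
Conditions: 3 (1.2 equiv), toluene, 80 °C
Reagents that add atoms: none
Why: Wittig olefination with the formyl-stabilised ylide is E-selective, and the saturated aldehyde 2 should react faster than the conjugated product 4, which limits a second homologation; no stereocentre is formed.

**Step 3**
Reactants: 4 (E)-18-oxooctadec-16-enoic acid; 5 pyruvic acid
Product: 8 15-[(2R)-3-formyl-4-methyl-5-oxo-2,5-dihydrofuran-2-yl]pentadecanoic acid, via β-pyruvoyloxy aldehyde 6 (not isolated), via aldol lactone 7 (not isolated)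
Conditions: (S)-2-[diphenyl(tert-butyldimethylsilyloxy)methyl]pyrrolidine (20 mol%), 5 (1.5 equiv), toluene, 0 °C to rt
Reagents that add atoms: none
Why: Proposed new method: the secondary amine condenses with enal 4 to an (E)-iminium ion whose pyruvate counter-ion adds reversibly through oxygen to C-β (the later C5); the resulting enamine carbon (the later C4) adds to the pyruvoyl ketone (the later C3), which O-acylation has turned into a highly electrophilic α-keto ester, and E1cB loss of water from 7 followed by hydrolysis releases 8 and the amine. The closest known reaction type is the diarylprolinol silyl ether catalysed asymmetric domino oxa-Michael/aldol condensation of salicylaldehydes with enals to 2H-chromene-3-carbaldehydes; new here are a carboxylic acid as oxygen donor and a ketone as aldol acceptor. The butenolide ring (O1, C2, C3, C4, C5) closes in a 5-(enolexo)-exo-trig aldol addition. C5 is set by the catalyst: the diphenyl(silyloxy)methyl group shields one face of the s-trans iminium ion, the oxygen enters at the open Re face of C-β, and the usual model for the (S)-amine predicts (R). Because the oxa-Michael step is reversible, both adduct epimers and any (Z)-enal should funnel through the faster-cyclising enamine, and dehydration makes the outcome irreversible since C4 then carries no hydrogen. The step needs O- instead of C-attack of pyruvate and 1,4- instead of 1,2-addition: the hindered amine should not form an enamine with the methyl ketone, acylal formation at the formyl group is reversible, and the ω-carboxyl adds without a ketone to trap it.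

**Step 4**
Reactants: 8 15-[(2R)-3-formyl-4-methyl-5-oxo-2,5-dihydrofuran-2-yl]pentadecanoic acid
Product: 9 (2R)-2-(14-carboxytetradecyl)-4-methyl-5-oxo-2,5-dihydrofuran-3-carboxylic acid
Conditions: NaClO2, NaH2PO4, 2-methyl-2-butene, t-BuOH/H2O, 0 °C to rt
Reagents that add atoms: sodium chlorite, [Na+].[O-]Cl=O
Why: Pinnick (chlorite) oxidation should convert the conjugated aldehyde into the acid in a weakly acidic buffer that neither opens the lactone nor deprotonates C5, with 2-methyl-2-butene trapping HOCl; the stereocentre is untouched.

**Compound list**
1 | 16-hydroxyhexadecanoic acid | OCCCCCCCCCCCCCCCC(=O)O | starting material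
2 | 16-oxohexadecanoic acid | O=CCCCCCCCCCCCCCCC(=O)O | intermediate
3 | (triphenylphosphoranylidene)acetaldehyde | O=CC=P(c1ccccc1)(c1ccccc1)c1ccccc1 | starting material
4 | (E)-18-oxooctadec-16-enoic acid | O=C/C=C/CCCCCCCCCCCCCCC(=O)O | intermediate
5 | pyruvic acid (2-oxopropanoic acid) | CC(=O)C(=O)O | starting material
6 | (16R)-18-oxo-16-[(2-oxopropanoyl)oxy]octadecanoic acid, oxa-Michael adduct, carried as its enamine with the amine catalyst | CC(=O)C(=O)O[C@@H](CC=O)CCCCCCCCCCCCCCC(=O)O | intermediate (not isolated)
7 | 15-[(2R)-3-formyl-4-hydroxy-4-methyl-5-oxooxolan-2-yl]pentadecanoic acid, aldol adduct, configuration at the two other ring carbons undefined and lost on dehydration | CC1(O)C(C=O)[C@@H](CCCCCCCCCCCCCCC(=O)O)OC1=O | intermediate (not isolated)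
8 | 15-[(2R)-3-formyl-4-methyl-5-oxo-2,5-dihydrofuran-2-yl]pentadecanoic acid | CC1=C(C=O)[C@@H](CCCCCCCCCCCCCCC(=O)O)OC1=O | intermediate
9 | (2R)-2-(14-carboxytetradecyl)-4-methyl-5-oxo-2,5-dihydrofuran-3-carboxylic acid | CC1=C(C(=O)O)[C@@H](CCCCCCCCCCCCCCC(=O)O)OC1=O | target

**Totals.** Total steps: 4. Longest linear sequence: 4 steps.

**Steps most likely to fail**

Step 3 (proposed new method). Conjugate addition of the weakly nucleophilic carboxylate may be too slow, so that dienamine formation and self-condensation of 4, or amine-promoted aldol chemistry at the methyl group of 5, take over. Facial control may also be lost if both enamine epimers cyclise at similar rates, and C5 may epimerise through the lactone dienolate on long exposure to the amine. The fallback uses known chemistry with a different ring construction; it sets out from 2 and returns at 9. SnCl2-catalysed homologation of 2 with tert-butyl diazoacetate (Roskamp reaction) should give 18-tert-butoxy-16,18-dioxooctadecanoic acid F1. Asymmetric hydrogenation with RuCl2[(R)-BINAP] and H2 in MeOH should give (16R)-18-tert-butoxy-16-hydroxy-18-oxooctadecanoic acid F2, which fixes the later C5 with its oxygen in place. F2 is deprotonated with LDA (3.2 equiv, THF, −78 to −30 °C) at the carboxyl, the hydroxyl and the ester α-carbon; the enolate adds to the ketone of methyl pyruvate, and the C16 alkoxide closes onto the pyruvate ester to give 15-[(2R)-3-(tert-butoxycarbonyl)-4-hydroxy-4-methyl-5-oxooxolan-2-yl]pentadecanoic acid F3. MsCl/Et3N in CH2Cl2 at 0 °C should eliminate the tertiary alcohol toward the ester-activated C–H to give 15-[(2R)-3-(tert-butoxycarbonyl)-4-methyl-5-oxo-2,5-dihydrofuran-2-yl]pentadecanoic acid F4. CF3CO2H in CH2Cl2 then cleaves the tert-butyl ester to 9.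

Step 2. Protonation of the ylide by the carboxylic acid may slow the olefination, and a second olefination of product 4 by the ylide may lead on to the dienal. The fallback sets out from 2 and returns at 4. Wittig reaction of 2 with the ylide from (1,3-dioxolan-2-ylmethyl)triphenylphosphonium bromide and KOtBu (2.2 equiv, THF, 0 °C to rt) should give 17-(1,3-dioxolan-2-yl)heptadec-16-enoic acid F5 as an E/Z mixture; this masked enal cannot be olefinated again. Aqueous HCl in THF then cleaves the acetal and equilibrates the enal to the (E)-isomer 4.

Step 1. Over-oxidation to the diacid by adventitious water and loss of the aldehyde acid by oligomerisation on concentration are possible. The fallback sets out from 1 and returns at 2 and replaces alcohol dehydrogenation by substitution and elimination. 48% aqueous HBr with catalytic H2SO4 at reflux should give 16-bromohexadecanoic acid F6. Trimethylamine N-oxide in DMSO then displaces bromide, and the alkoxyammonium salt fragments to aldehyde 2, which cannot be oxidised further under these conditions.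

**Further compounds**
F1 | step 3 | 18-tert-butoxy-16,18-dioxooctadecanoic acid | CC(C)(C)OC(=O)CC(=O)CCCCCCCCCCCCCCC(=O)O
F2 | step 3 | (16R)-18-tert-butoxy-16-hydroxy-18-oxooctadecanoic acid | CC(C)(C)OC(=O)C[C@H](O)CCCCCCCCCCCCCCC(=O)O
F3 | step 3 | 15-[(2R)-3-(tert-butoxycarbonyl)-4-hydroxy-4-methyl-5-oxooxolan-2-yl]pentadecanoic acid | CC1(O)C(C(=O)OC(C)(C)C)[C@@H](CCCCCCCCCCCCCCC(=O)O)OC1=O
F4 | step 3 | 15-[(2R)-3-(tert-butoxycarbonyl)-4-methyl-5-oxo-2,5-dihydrofuran-2-yl]pentadecanoic acid | CC1=C(C(=O)OC(C)(C)C)[C@@H](CCCCCCCCCCCCCCC(=O)O)OC1=O
F5 | step 2 | 17-(1,3-dioxolan-2-yl)heptadec-16-enoic acid (E/Z mixture) | O=C(O)CCCCCCCCCCCCCCC=CC1OCCO1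
F6 | step 1 | 16-bromohexadecanoic acid | BrCCCCCCCCCCCCCCCC(=O)O
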